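A direct plan would esterify (2E,6E)-farnesol 1 with 2,4-dihydroxybenzoic acid A1 to (2E,6E)-farnesyl 2,4-dihydroxybenzoate A2, mask both phenols as the bis(methoxymethyl) ether A3, and methylenate the ester carbonyl with a titanium methylidene (Cp2Ti=CH2) to allyl vinyl ether A4. A catalyst-controlled Claisen rearrangement would then form the C2–C3 bond and the quaternary centre, and acid would cleave the acetals. Its weakest steps would be:
- the enantioselective [3,3] shift, because this carbonyl-free enol ether would offer a chiral catalyst no second binding point and the thermal background would give racemate;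
- the ester methylenation, whose electron-rich enol ether would be acid-labile and hard to purify;
- the phenol protection and deprotection, which would add length without complexity.

The route rests on the C3–vinyl disconnection. The target has its C1 carbonyl two bonds from quaternary C3, and C1–C3 with the methyl and the C4–C12 chain are the allylic alcohol unit and tail of (2E,6E)-farnesol 1. An enantioselective palladium-catalysed redox-relay Heck reaction would join vinyl triflate 2, an electrophile, to C3, the latent β-acceptor carbon (a union of like polarity), create the quaternary stereocentre under ligand control and oxidise C1 to the aldehyde in one operation on the unprotected commercial alcohol. No ester, enol ether or sigmatropic step would remain; protecting groups would enter only with the arene, joined afterwards by aryllithium addition and oxidation.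

Key step: step 1

Assumption: one enantiomer of the pyridine-oxazoline ligand is taken to deliver the vinyl group to the C3 Re face of the (2E)-alkene; which one would be established on the first run, both being equally accessible from tert-leucinol.

Step 1
Reactants: 1 (2E,6E)-farnesol; 2 ethenyl trifluoromethanesulfonate (vinyl triflate)
Product: 4 (3R,6E)-3-ethenyl-3,7,11-trimethyldodeca-6,10-dienal, via enol 3 (not isolated)
Conditions: Pd2(dba)3 (3 mol%), 4-tert-butyl-2-[5-(trifluoromethyl)pyridin-2-yl]-4,5-dihydrooxazole (8 mol%) of the handedness that delivers (3R)-4, 1 (1.5 equiv), 2 (1.0 equiv), 2,6-di-tert-butyl-4-methylpyridine (1.2 equiv), 3 Å MS, DMA, rt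
Reagents that add atoms: none
Why: Oxidative addition of 2 to zerovalent palladium should give a cationic vinylpalladium complex (divalent palladium) that inserts the C2=C3 alkene of 1 with the vinyl group on C3, the carbon distal to the hydroxyl, and palladium on C2; because C3 then bears no hydrogen, β-hydride elimination can only run toward C1 and releases enol 3, which tautomerises to aldehyde 4, while the hindered pyridine takes up the triflic acid so that neither the allylic alcohol nor the trisubstituted alkenes are ionised. The closest known reaction type is the enantioselective redox-relay Heck alkenylation of trisubstituted alkenols with alkenyl triflates, which gives allylic quaternary centres at or beyond the β-position of the new carbonyl. No ring is closed. The C3 stereocentre is set in the migratory insertion by the tert-butyl oxazoline of the ligand, which must steer the vinyl group to the C3 Re face (C2 > C4 > CH3 clockwise) of the (2E)-alkene to give (R); geometrically pure (2E)-1 is required, because the (2Z)-isomer would give the other enantiomer. The step needs site selectivity for C2=C3 over the C6=C7 and C10=C11 alkenes and over the new vinyl group: the hydroxyl polarises and can pre-coordinate only the allylic alkene, the relay there ends at once in a carbonyl, the vinyl group of 4 is shielded by the adjacent quaternary carbon, and the excess of 1 competes with 4 for the catalyst.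

Step 2
Reactants: 5 4-bromobenzene-1,3-diol
Product: 6 1-bromo-2,4-bis(methoxymethoxy)benzene
Conditions: MOMCl (2.5 equiv), iPr2NEt (3 equiv), CH2Cl2, 0 °C to rt
Reagents that add atoms: chloromethyl methyl ether (MOMCl), COCCl
Why: Williamson-type O-alkylation of both phenols by the oxocarbenium-like chloromethyl ether under amine base; the aryl bromide is inert, and the acetals are chosen because they survive butyllithium, stabilise the ortho aryllithium by coordination and leave under mild acid.

Step 3
Reactants: 6 1-bromo-2,4-bis(methoxymethoxy)benzene; 4 (3R,6E)-3-ethenyl-3,7,11-trimethyldodeca-6,10-dienal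
Product: 8 (3R,6E)-1-[2,4-bis(methoxymethoxy)phenyl]-3-ethenyl-3,7,11-trimethyldodeca-6,10-dien-1-ol (both C1 epimers), via aryllithium 7 (not isolated)
Conditions: 6 (1.3 equiv), n-BuLi (1.25 equiv), THF, −78 °C, 30 min; then 4 (1.0 equiv), −78 to −40 °C; then H2O
Reagents that add atoms: none
Why: Bromine–lithium exchange, fast at −78 °C and helped by the ortho acetal oxygen, followed by 1,2-addition of 7 to the aldehyde; the C1 carbinol should form as both epimers, which is of no consequence because C1 becomes the ketone, and C3, a quaternary carbon β to the carbonyl, cannot epimerise.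

Step 4
Reactants: 8 (3R,6E)-1-[2,4-bis(methoxymethoxy)phenyl]-3-ethenyl-3,7,11-trimethyldodeca-6,10-dien-1-ol
Product: 9 (3R,6E)-1-[2,4-bis(methoxymethoxy)phenyl]-3-ethenyl-3,7,11-trimethyldodeca-6,10-dien-1-one
Conditions: activated MnO2 (15 equiv), CH2Cl2, rt to 40 °C
Reagents that add atoms: none
Why: Heterogeneous MnO2 oxidation of a benzylic alcohol, accelerated by the electron-rich arene; the isolated alkenes, the vinyl group and the acetals are inert, and both C1 epimers should converge on the one ketone.

Step 5
Reactants: 9 (3R,6E)-1-[2,4-bis(methoxymethoxy)phenyl]-3-ethenyl-3,7,11-trimethyldodeca-6,10-dien-1-one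
Product: 10 (3R,6E)-1-(2,4-dihydroxyphenyl)-3-ethenyl-3,7,11-trimethyldodeca-6,10-dien-1-one
Conditions: HCl (1 M in MeOH), 25 °C
Reagents that add atoms: none
Why: Acid-catalysed acetal exchange should transfer both methoxymethyl groups to methanol as dimethoxymethane; dilute acid at room temperature should spare the trisubstituted alkenes, and C3 carries no acidic hydrogen, so its configuration is not at risk.

Compound list
1 | (2E,6E)-farnesol, (2E,6E)-3,7,11-trimethyldodeca-2,6,10-trien-1-ol | OC/C=C(\C)CC/C=C(\C)CCC=C(C)C | starting material
2 | ethenyl trifluoromethanesulfonate (vinyl triflate) | C=COS(=O)(=O)C(F)(F)F | starting material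
3 | (1E,3S,6E)-3-ethenyl-3,7,11-trimethyldodeca-1,6,10-trien-1-ol (enol; same spatial arrangement at C3 as in 4, the descriptor changes because the enol arm outranks vinyl; the 1Z enol would tautomerise alike) | C=C[C@](C)(CC/C=C(\C)CCC=C(C)C)/C=C/O | intermediate
4 | (3R,6E)-3-ethenyl-3,7,11-trimethyldodeca-6,10-dienal | C=C[C@](C)(CC/C=C(\C)CCC=C(C)C)CC=O | intermediate
5 | 4-bromobenzene-1,3-diol (4-bromoresorcinol) | Oc1ccc(Br)c(O)c1 | starting material
6 | 1-bromo-2,4-bis(methoxymethoxy)benzene | COCOc1ccc(Br)c(OCOC)c1 | intermediate
7 | [2,4-bis(methoxymethoxy)phenyl]lithium | [Li]c1ccc(OCOC)cc1OCOC | intermediate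
8 | (3R,6E)-1-[2,4-bis(methoxymethoxy)phenyl]-3-ethenyl-3,7,11-trimethyldodeca-6,10-dien-1-ol, both C1 epimers | C=C[C@](C)(CC/C=C(\C)CCC=C(C)C)CC(O)c1ccc(OCOC)cc1OCOC | intermediate
9 | (3R,6E)-1-[2,4-bis(methoxymethoxy)phenyl]-3-ethenyl-3,7,11-trimethyldodeca-6,10-dien-1-one | C=C[C@](C)(CC/C=C(\C)CCC=C(C)C)CC(=O)c1ccc(OCOC)cc1OCOC | intermediate
10 | (3R,6E)-1-(2,4-dihydroxyphenyl)-3-ethenyl-3,7,11-trimethyldodeca-6,10-dien-1-one | C=C[C@](C)(CC/C=C(\C)CCC=C(C)C)CC(=O)c1ccc(O)cc1O | target

Total step count: 5. Longest linear sequence: 4 steps (steps 1, 3, 4, 5 from 1; equally steps 2, 3, 4, 5 from 5).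

Steps most likely to fail

Step 1. The cationic vinylpalladium species might insert at the C6=C7 or C10=C11 alkene or at the vinyl group of the product, or the facial selectivity at C3 might be insufficient. The fallback would set out from 1 and come back at 4 by a copper-catalysed enantioselective SN2′ allylic alkylation, which builds the C2–C3 bond instead. Alcohol 1 would be converted (MsCl, LiCl, 2,4,6-collidine, DMF, 0 °C) into (2E,6E)-farnesyl chloride F1. F1 would be treated with (1,3-dioxolan-2-ylmethyl)magnesium bromide, CuTC (monovalent copper thiophene-2-carboxylate) and a chiral phosphoramidite ligand in CH2Cl2 at −78 °C, the ligand enantiomer being chosen for γ-attack on the face that gives 2-[(2R,5E)-2-ethenyl-2,6,10-trimethylundeca-5,9-dien-1-yl]-1,3-dioxolane F2. Hydrolysis of the acetal (aqueous AcOH, THF, rt) would give 4.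

Step 3. The basic aryllithium might deprotonate the α-methylene of the aldehyde instead of adding, returning 4 and the reduced arene. The fallback would set out from 4 and come back at 9, replacing carbonyl addition and oxidation by acyl substitution. Aldehyde 4 would be oxidised under Pinnick conditions (NaClO2, NaH2PO4, 2-methylbut-2-ene, t-BuOH/H2O) to (3R,6E)-3-ethenyl-3,7,11-trimethyldodeca-6,10-dienoic acid F3. Coupling with N,O-dimethylhydroxylamine hydrochloride (EDC, iPr2NEt, CH2Cl2) would give the Weinreb amide (3R,6E)-3-ethenyl-N-methoxy-N,3,7,11-tetramethyldodeca-6,10-dienamide F4. F4 would take up 7 at −78 °C through the stable chelated tetrahedral intermediate and give 9 directly, so that step 4 would not be needed.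

Step 5. Acid might hydrate, hydrochlorinate or cyclise the trisubstituted alkenes, or add the free phenol to an alkene, before both acetals are gone. The fallback would set out from 5 and 4 and come back at 10 with protecting groups that leave under neutral conditions. Diol 5 would be alkylated (allyl bromide, K2CO3, acetone) to 1-bromo-2,4-bis(prop-2-en-1-yloxy)benzene F5, which n-BuLi at −78 °C would convert into [2,4-bis(prop-2-en-1-yloxy)phenyl]lithium F6. Addition of F6 to 4 would give (3R,6E)-1-[2,4-bis(prop-2-en-1-yloxy)phenyl]-3-ethenyl-3,7,11-trimethyldodeca-6,10-dien-1-ol F7, and MnO2 would oxidise it to (3R,6E)-1-[2,4-bis(prop-2-en-1-yloxy)phenyl]-3-ethenyl-3,7,11-trimethyldodeca-6,10-dien-1-one F8. Pd(PPh3)4 (zerovalent palladium) with morpholine in THF at rt would transfer both allyl groups to the amine and give 10.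

Further compounds
F1 | step 1 | (2E,6E)-farnesyl chloride, (2E,6E)-1-chloro-3,7,11-trimethyldodeca-2,6,10-triene | ClC/C=C(\C)CC/C=C(\C)CCC=C(C)C
F2 | step 1 | 2-[(2R,5E)-2-ethenyl-2,6,10-trimethylundeca-5,9-dien-1-yl]-1,3-dioxolane | C=C[C@](C)(CC/C=C(\C)CCC=C(C)C)CC1OCCO1
F3 | step 3 | (3R,6E)-3-ethenyl-3,7,11-trimethyldodeca-6,10-dienoic acid | C=C[C@](C)(CC/C=C(\C)CCC=C(C)C)CC(=O)O
F4 | step 3 | (3R,6E)-3-ethenyl-N-methoxy-N,3,7,11-tetramethyldodeca-6,10-dienamide | C=C[C@](C)(CC/C=C(\C)CCC=C(C)C)CC(=O)N(C)OC
F5 | step 5 | 1-bromo-2,4-bis(prop-2-en-1-yloxy)benzene | C=CCOc1ccc(Br)c(OCC=C)c1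
F6 | step 5 | [2,4-bis(prop-2-en-1-yloxy)phenyl]lithium | [Li]c1ccc(OCC=C)cc1OCC=C
F7 | step 5 | (3R,6E)-1-[2,4-bis(prop-2-en-1-yloxy)phenyl]-3-ethenyl-3,7,11-trimethyldodeca-6,10-dien-1-ol, both C1 epimers | C=C[C@](C)(CC/C=C(\C)CCC=C(C)C)CC(O)c1ccc(OCC=C)cc1OCC=C
F8 | step 5 | (3R,6E)-1-[2,4-bis(prop-2-en-1-yloxy)phenyl]-3-ethenyl-3,7,11-trimethyldodeca-6,10-dien-1-one | C=C[C@](C)(CC/C=C(\C)CCC=C(C)C)CC(=O)c1ccc(OCC=C)cc1OCC=C
A1 | direct plan | 2,4-dihydroxybenzoic acid | O=C(O)c1ccc(O)cc1O
A2 | direct plan | (2E,6E)-farnesyl 2,4-dihydroxybenzoate | O=C(OC/C=C(\C)CC/C=C(\C)CCC=C(C)C)c1ccc(O)cc1O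
A3 | direct plan | (2E,6E)-farnesyl 2,4-bis(methoxymethoxy)benzoate | COCOc1ccc(C(=O)OC/C=C(\C)CC/C=C(\C)CCC=C(C)C)c(OCOC)c1
A4 | direct plan | 1-{1-[(2E,6E)-farnesyloxy]ethenyl}-2,4-bis(methoxymethoxy)benzene | C=C(OC/C=C(\C)CC/C=C(\C)CCC=C(C)C)c1ccc(OCOC)cc1OCOC
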